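**Retrosynthetic overview**

1. The target comes from the bicyclic C8 silyl ether by desilylation and selective acetylation of the secondary hydroxyl.
2. Ring A is formed last, in one operation on a 3-(1-silyloxy-2-oxopropyl)dihydropyranone: 1-ethoxyvinyllithium (a masked acetyl anion) makes C6–C7 at the methyl ketone and sets C7 by Felkin–Anh control, then the unveiled methyl ketone condenses onto the C4a vinylogous-ester carbonyl (C4a=C5).
3. Ring B is formed first, by 6-endo oxa-Michael closure of a hydroxy ynone made from a dienyl acetylide and a Weinreb amide.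
4. C8 and C8a come from an Evans syn aldol of a 3-silyloxypropanoyl imide with 2,2-dimethoxypropanal (masked pyruvaldehyde).
5. The side chain comes from (S)-2-methylbutan-1-ol by a Still–Gennari olefination (Z) and a Horner–Wadsworth–Emmons olefination (E).

Assumption: the two phosphonate reagents, methyl 2,2-dimethoxypropanoate and 3-[(tert-butyldimethylsilyl)oxy]propanoic acid are bought as catalogue compounds; positions are given in the isochromene numbering of the target.

**Route**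

Step 1
Reactants: 1 (S)-2-methylbutan-1-ol; 2 methyl 2-[bis(2,2,2-trifluoroethoxy)phosphoryl]propanoate
Product: 4 methyl (2Z,4S)-2,4-dimethylhex-2-enoate, via (S)-2-methylbutanal 3 (not isolated)
Conditions: NaOCl, KBr, TEMPO (cat.), CH2Cl2/H2O, 0 °C; dried CH2Cl2 layer added to 2, KN(SiMe3)2, 18-crown-6, THF, −78 °C
Reagents that add atoms: none
Why: TEMPO/NaOCl oxidation gives the α-chiral aldehyde without epimerisation, and the Still–Gennari variant of the Horner–Wadsworth–Emmons olefination delivers the (Z)-trisubstituted enoate under kinetic control; the stereocentre comes from 1.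

Step 2
Reactants: 4 methyl (2Z,4S)-2,4-dimethylhex-2-enoate
Product: 5 (2Z,4S)-2,4-dimethylhex-2-en-1-ol
Conditions: i-Bu2AlH, CH2Cl2, −78 °C; aq. KNaC4H4O6
Reagents that add atoms: none
Why: Low-temperature aluminium hydride 1,2-reduction of the enoate gives the allylic alcohol without touching the (Z)-alkene or the stereocentre.

Step 3
Reactants: 5 (2Z,4S)-2,4-dimethylhex-2-en-1-ol; 6 diethyl [3-(trimethylsilyl)prop-2-yn-1-yl]phosphonate
Product: 8 [(3E,5Z,7S)-5,7-dimethylnona-3,5-dien-1-yn-1-yl]trimethylsilane, via (2Z,4S)-2,4-dimethylhex-2-enal 7 (not isolated)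
Conditions: MnO2, CH2Cl2, rt, filter; then 6, LiN(SiMe3)2, THF, −78 → 0 °C
Reagents that add atoms: none
Why: MnO2 oxidises only the allylic alcohol and keeps the (Z)-geometry, and the Horner–Wadsworth–Emmons reaction of the lithiated propargyl phosphonate forms the new disubstituted alkene as the (E)-isomer.

Step 4
Reactants: 9 methyl 2,2-dimethoxypropanoate
Product: 10 2,2-dimethoxypropanal
Conditions: i-Bu2AlH, CH2Cl2, −78 °C; aq. KNaC4H4O6
Reagents that add atoms: none
Why: The α,α-dialkoxy ester forms a stable tetrahedral aluminate at −78 °C, so the hydride reduction stops at the aldehyde.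

Step 5
Reactants: 11 3-[(tert-butyldimethylsilyl)oxy]propanoic acid; 12 (R)-4-benzyloxazolidin-2-one
Product: 14 (R)-4-benzyl-3-{3-[(tert-butyldimethylsilyl)oxy]propanoyl}oxazolidin-2-one, via mixed pivalic anhydride 13 (not isolated)
Conditions: pivaloyl chloride, Et3N, THF, −20 °C; then 12, LiCl, rt
Reagents that add atoms: none
Why: Mixed-anhydride N-acylation attaches the acyl chain to the Evans auxiliary at the less hindered carbonyl of the anhydride.

Step 6
Reactants: 14 (R)-4-benzyl-3-{3-[(tert-butyldimethylsilyl)oxy]propanoyl}oxazolidin-2-one; 10 2,2-dimethoxypropanal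
Product: 16 (R)-4-benzyl-3-[(2R,3R)-2-{[(tert-butyldimethylsilyl)oxy]methyl}-3-hydroxy-4,4-dimethoxypentanoyl]oxazolidin-2-one, via dibutylboron enolate 15 (not isolated)
Conditions: Bu2BOTf, i-Pr2NEt, CH2Cl2, 0 °C; 10, −78 → 0 °C; H2O2, pH 7 buffer, MeOH
Reagents that add atoms: none
Why: Evans syn aldol: the (Z)-boron enolate reacts through a Zimmerman–Traxler chair on the face away from the benzyl group of the (R)-auxiliary, which sets C8a and C8 as the (2R,3R) syn pair; the aldehyde has no α-hydrogen and cannot enolise.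

Step 7
Reactants: 16 (R)-4-benzyl-3-[(2R,3R)-2-{[(tert-butyldimethylsilyl)oxy]methyl}-3-hydroxy-4,4-dimethoxypentanoyl]oxazolidin-2-one
Product: 17 (2R,3R)-2-{[(tert-butyldimethylsilyl)oxy]methyl}-3-hydroxy-N,4,4-trimethoxy-N-methylpentanamide
Conditions: MeNHOMe·HCl, AlMe3, CH2Cl2, −15 → 0 °C; aq. KNaC4H4O6
Reagents that add atoms: N,O-dimethylhydroxylamine hydrochloride, CNOC.Cl
Why: Aluminium amide transamination (Weinreb amide formation), assisted by the free β-hydroxyl, releases the auxiliary without epimerising the α-centre.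

Step 8
Reactants: 17 (2R,3R)-2-{[(tert-butyldimethylsilyl)oxy]methyl}-3-hydroxy-N,4,4-trimethoxy-N-methylpentanamide
Product: 18 (2R,3R)-3-[(tert-butyldimethylsilyl)oxy]-2-{[(tert-butyldimethylsilyl)oxy]methyl}-N,4,4-trimethoxy-N-methylpentanamide
Conditions: TBSOTf, 2,6-lutidine, CH2Cl2, −78 °C
Reagents that add atoms: tert-butyldimethylsilyl trifluoromethanesulfonate, CC(C)(C)[Si](C)(C)OS(=O)(=O)C(F)(F)F
Why: Low-temperature silylation of the secondary alcohol installs a bulky non-chelating group that later steers the addition at C7 and keeps this oxygen out of the ring B closure.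

Step 9
Reactants: 18 (2R,3R)-3-[(tert-butyldimethylsilyl)oxy]-2-{[(tert-butyldimethylsilyl)oxy]methyl}-N,4,4-trimethoxy-N-methylpentanamide; 8 [(3E,5Z,7S)-5,7-dimethylnona-3,5-dien-1-yn-1-yl]trimethylsilane
Product: 23 (3R)-3-[(1R)-1-[(tert-butyldimethylsilyl)oxy]-2-oxopropyl]-6-[(1E,3Z,5S)-3,5-dimethylhepta-1,3-dien-1-yl]-2,3-dihydro-4H-pyran-4-one, via dienynyllithium 19 (not isolated), via bis-silyl ynone ketal 20 (not isolated), via hydroxy ynone ketal 21 (not isolated), via dihydropyranone ketal 22 (not isolated)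
Conditions: 8, MeLi·LiBr, THF, 0 °C → rt; 18, −78 → 0 °C; then 1 M HCl, THF, rt
Reagents that add atoms: water, O
Why: MeLi cleaves the alkynyl–silicon bond and the acetylide acylates once on the Weinreb amide (chelated tetrahedral adduct); aqueous acid then removes the primary silyl ether, closes ring B by 6-endo-dig oxa-Michael addition and hydrolyses the dimethyl ketal while the hindered secondary silyl ether survives, with no stereocentre formed or touched.

Step 10
Reactants: 23 (3R)-3-[(1R)-1-[(tert-butyldimethylsilyl)oxy]-2-oxopropyl]-6-[(1E,3Z,5S)-3,5-dimethylhepta-1,3-dien-1-yl]-2,3-dihydro-4H-pyran-4-one; 24 ethyl vinyl ether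
Product: 28 (7R,8R,8aR)-8-[(tert-butyldimethylsilyl)oxy]-3-[(1E,3Z,5S)-3,5-dimethylhepta-1,3-dien-1-yl]-7-hydroxy-7-methyl-1,7,8,8a-tetrahydro-6H-isochromen-6-one, via 1-ethoxyvinyllithium 25 (not isolated), via enol ether carbinol 26 (not isolated), via hydroxy diketone 27 (not isolated)
Conditions: 24, t-BuLi, THF, −78 → 0 °C; 23, THF, −78 °C; then 1 M HCl, THF, 0 °C → rt
Reagents that add atoms: water, O
Why: Proposed new method: 1-ethoxyvinyllithium, a masked acetyl anion, adds to the C7 methyl ketone (far more electrophilic than the vinylogous-ester carbonyl) anti to the C8 silyloxy group (polar Felkin–Anh, non-chelating silyl ether), which gives the C7 hydroxyl cis to the C8 oxygen; acid hydrolysis of the enol ether unveils a methyl ketone whose only enol (C7 is quaternary) attacks the O-protonated vinylogous-ester carbonyl C4a and dehydrates to the conjugated dienone, closing ring A; the closest known reactions are α-alkoxyvinyllithium additions to ketones and acid-promoted Robinson-type aldol cyclodehydrations (Stork–Danheiser-type 1,2-additions to vinylogous esters).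

Step 11
Reactants: 28 (7R,8R,8aR)-8-[(tert-butyldimethylsilyl)oxy]-3-[(1E,3Z,5S)-3,5-dimethylhepta-1,3-dien-1-yl]-7-hydroxy-7-methyl-1,7,8,8a-tetrahydro-6H-isochromen-6-one
Product: 29 (7R,8R,8aR)-3-[(1E,3Z,5S)-3,5-dimethylhepta-1,3-dien-1-yl]-7,8-dihydroxy-7-methyl-1,7,8,8a-tetrahydro-6H-isochromen-6-one
Conditions: HF·pyridine, pyridine, THF, 0 °C → rt
Reagents that add atoms: none
Why: Buffered fluoride desilylation frees the C8 alcohol without strong base, so β-elimination across C8a–C8 is avoided.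

Step 12
Reactants: 29 (7R,8R,8aR)-3-[(1E,3Z,5S)-3,5-dimethylhepta-1,3-dien-1-yl]-7,8-dihydroxy-7-methyl-1,7,8,8a-tetrahydro-6H-isochromen-6-one
Product: 30 (7R,8R,8aR)-3-[(1E,3Z,5S)-3,5-dimethylhepta-1,3-dien-1-yl]-7-hydroxy-7-methyl-6-oxo-6,7,8,8a-tetrahydro-1H-isochromen-8-yl acetate
Conditions: Ac2O, pyridine, DMAP (cat.), CH2Cl2, 0 °C
Reagents that add atoms: acetic anhydride, CC(=O)OC(C)=O
Why: DMAP-catalysed (Steglich-type) acetylation takes the secondary C8 hydroxyl and leaves the hindered tertiary C7 hydroxyl, under conditions too weakly basic to epimerise C8a or eliminate the acetate.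

**Compound list**

1 | (S)-2-methylbutan-1-ol | CC[C@H](C)CO | starting material
2 | methyl 2-[bis(2,2,2-trifluoroethoxy)phosphoryl]propanoate | COC(=O)C(C)P(=O)(OCC(F)(F)F)OCC(F)(F)F | starting material
3 | (S)-2-methylbutanal | CC[C@H](C)C=O | intermediate
4 | methyl (2Z,4S)-2,4-dimethylhex-2-enoate | CC[C@H](C)/C=C(C)\C(=O)OC | intermediate
5 | (2Z,4S)-2,4-dimethylhex-2-en-1-ol | CC[C@H](C)/C=C(C)\CO | intermediate
6 | diethyl [3-(trimethylsilyl)prop-2-yn-1-yl]phosphonate | CCOP(=O)(CC#C[Si](C)(C)C)OCC | starting material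
7 | (2Z,4S)-2,4-dimethylhex-2-enal | CC[C@H](C)/C=C(C)\C=O | intermediate
8 | [(3E,5Z,7S)-5,7-dimethylnona-3,5-dien-1-yn-1-yl]trimethylsilane | CC[C@H](C)/C=C(C)\C=C\C#C[Si](C)(C)C | intermediate
9 | methyl 2,2-dimethoxypropanoate | COC(=O)C(C)(OC)OC | starting material
10 | 2,2-dimethoxypropanal | CC(OC)(OC)C=O | intermediate
11 | 3-[(tert-butyldimethylsilyl)oxy]propanoic acid | OC(=O)CCO[Si](C)(C)C(C)(C)C | starting material
12 | (R)-4-benzyloxazolidin-2-one | O=C1N[C@H](Cc2ccccc2)CO1 | starting material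
13 | 3-[(tert-butyldimethylsilyl)oxy]propanoic pivalic anhydride | CC(C)(C)C(=O)OC(=O)CCO[Si](C)(C)C(C)(C)C | intermediate
14 | (R)-4-benzyl-3-{3-[(tert-butyldimethylsilyl)oxy]propanoyl}oxazolidin-2-one | O=C(CCO[Si](C)(C)C(C)(C)C)N1[C@H](Cc2ccccc2)COC1=O | intermediate
15 | (Z)-dibutylboron enolate of 14 | CCCCB(CCCC)O/C(=C\CO[Si](C)(C)C(C)(C)C)N1[C@H](Cc2ccccc2)COC1=O | intermediate
16 | (R)-4-benzyl-3-[(2R,3R)-2-{[(tert-butyldimethylsilyl)oxy]methyl}-3-hydroxy-4,4-dimethoxypentanoyl]oxazolidin-2-one | CC(OC)(OC)[C@H](O)[C@@H](CO[Si](C)(C)C(C)(C)C)C(=O)N1[C@H](Cc2ccccc2)COC1=O | intermediate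
17 | (2R,3R)-2-{[(tert-butyldimethylsilyl)oxy]methyl}-3-hydroxy-N,4,4-trimethoxy-N-methylpentanamide | CC(OC)(OC)[C@H](O)[C@@H](CO[Si](C)(C)C(C)(C)C)C(=O)N(C)OC | intermediate
18 | (2R,3R)-3-[(tert-butyldimethylsilyl)oxy]-2-{[(tert-butyldimethylsilyl)oxy]methyl}-N,4,4-trimethoxy-N-methylpentanamide | CC(OC)(OC)[C@H](O[Si](C)(C)C(C)(C)C)[C@@H](CO[Si](C)(C)C(C)(C)C)C(=O)N(C)OC | intermediate
19 | [(3E,5Z,7S)-5,7-dimethylnona-3,5-dien-1-yn-1-yl]lithium | CC[C@H](C)/C=C(C)\C=C\C#C[Li] | intermediate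
20 | (3R,4R,8E,10Z,12S)-3-[(tert-butyldimethylsilyl)oxy]-4-{[(tert-butyldimethylsilyl)oxy]methyl}-2,2-dimethoxy-10,12-dimethyltetradeca-8,10-dien-6-yn-5-one | CC[C@H](C)/C=C(C)\C=C\C#CC(=O)[C@H](CO[Si](C)(C)C(C)(C)C)[C@@H](O[Si](C)(C)C(C)(C)C)C(C)(OC)OC | intermediate
21 | (3R,4R,8E,10Z,12S)-3-[(tert-butyldimethylsilyl)oxy]-4-(hydroxymethyl)-2,2-dimethoxy-10,12-dimethyltetradeca-8,10-dien-6-yn-5-one | CC[C@H](C)/C=C(C)\C=C\C#CC(=O)[C@H](CO)[C@@H](O[Si](C)(C)C(C)(C)C)C(C)(OC)OC | intermediate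
22 | (3R)-3-[(1R)-1-[(tert-butyldimethylsilyl)oxy]-2,2-dimethoxypropyl]-6-[(1E,3Z,5S)-3,5-dimethylhepta-1,3-dien-1-yl]-2,3-dihydro-4H-pyran-4-one | CC[C@H](C)/C=C(C)\C=C\C1=CC(=O)[C@H](CO1)[C@@H](O[Si](C)(C)C(C)(C)C)C(C)(OC)OC | intermediate
23 | (3R)-3-[(1R)-1-[(tert-butyldimethylsilyl)oxy]-2-oxopropyl]-6-[(1E,3Z,5S)-3,5-dimethylhepta-1,3-dien-1-yl]-2,3-dihydro-4H-pyran-4-one | CC[C@H](C)/C=C(C)\C=C\C1=CC(=O)[C@H](CO1)[C@@H](O[Si](C)(C)C(C)(C)C)C(C)=O | intermediate
24 | ethyl vinyl ether (ethoxyethene) | C=COCC | starting material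
25 | (1-ethoxyvinyl)lithium | [Li]C(=C)OCC | intermediate
26 | (3R)-3-[(1R,2R)-1-[(tert-butyldimethylsilyl)oxy]-3-ethoxy-2-hydroxy-2-methylbut-3-en-1-yl]-6-[(1E,3Z,5S)-3,5-dimethylhepta-1,3-dien-1-yl]-2,3-dihydro-4H-pyran-4-one | CC[C@H](C)/C=C(C)\C=C\C1=CC(=O)[C@H](CO1)[C@@H](O[Si](C)(C)C(C)(C)C)[C@@](C)(O)C(=C)OCC | intermediate
27 | (3R)-3-[(1R,2R)-1-[(tert-butyldimethylsilyl)oxy]-2-hydroxy-2-methyl-3-oxobutyl]-6-[(1E,3Z,5S)-3,5-dimethylhepta-1,3-dien-1-yl]-2,3-dihydro-4H-pyran-4-one | CC[C@H](C)/C=C(C)\C=C\C1=CC(=O)[C@H](CO1)[C@@H](O[Si](C)(C)C(C)(C)C)[C@@](C)(O)C(C)=O | intermediate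
28 | (7R,8R,8aR)-8-[(tert-butyldimethylsilyl)oxy]-3-[(1E,3Z,5S)-3,5-dimethylhepta-1,3-dien-1-yl]-7-hydroxy-7-methyl-1,7,8,8a-tetrahydro-6H-isochromen-6-one | CC[C@H](C)/C=C(C)\C=C\C1=CC2=CC(=O)[C@](C)(O)[C@H](O[Si](C)(C)C(C)(C)C)[C@H]2CO1 | intermediate
29 | (7R,8R,8aR)-3-[(1E,3Z,5S)-3,5-dimethylhepta-1,3-dien-1-yl]-7,8-dihydroxy-7-methyl-1,7,8,8a-tetrahydro-6H-isochromen-6-one | CC[C@H](C)/C=C(C)\C=C\C1=CC2=CC(=O)[C@](C)(O)[C@H](O)[C@H]2CO1 | intermediate
30 | (7R,8R,8aR)-3-[(1E,3Z,5S)-3,5-dimethylhepta-1,3-dien-1-yl]-7-hydroxy-7-methyl-6-oxo-6,7,8,8a-tetrahydro-1H-isochromen-8-yl acetate | CC[C@H](C)/C=C(C)\C=C\C1=CC2=CC(=O)[C@](C)(O)[C@H](OC(C)=O)[C@H]2CO1 | target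

**Step count and risks**

Total steps: 12. Longest linear sequence: 8 steps (steps 5–12, from 11 and 12 to 30). The side-chain branch (steps 1–3) and the aldehyde branch (step 4) join at steps 9 and 6.

Most likely to fail, step 10. The vinyllithium may enolise the methyl ketone or give poor Felkin selectivity, and the aldol closure onto a vinylogous-ester carbonyl is untested; prolonged acid could also isomerise the (3Z)-alkene. The fallback makes the two ring A bonds in the opposite order and lets a catalyst set C7. It sets out from 22, which is isolated when the acid stage of step 9 is run with camphorsulfonic acid in MeOH (this frees the primary alcohol and closes ring B but keeps the ketal). (Z)-2-Ethoxyvinyllithium (from (Z)-1-bromo-2-ethoxyethene and t-BuLi, THF, −78 °C) adds 1,2 to the ring ketone to give the tertiary allylic alcohol F1. Brief 1 M HCl in THF then causes allylic transposition and hydrolysis to the enal (formyl olefination) and unmasks the ketone, giving the keto dienal F2. A chiral aminoindanol-derived triazolium tetrafluoroborate with i-Pr2NEt in toluene then closes ring A by an intramolecular aldehyde–ketone benzoin reaction, in which the Breslow intermediate of the C6 aldehyde adds to the C7 ketone. The sequence comes back to the route at 28.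

Second, step 9. The acetylide may add sluggishly to the hindered amide, or the acid stage may not give clean selective desilylation, ring closure and ketal hydrolysis together. The fallback builds ring B from a 1,3-diketone instead of an ynone and sets out from 18 (and from 5 for the side chain). MeMgBr (THF, 0 °C) converts 18 into the methyl ketone F3. Alcohol 5 is taken by MnO2 and Ph3P=CHCHO (CH2Cl2, rt) to the dienal F4. The LiN(SiMe3)2 enolate of F3 (kinetic, methyl side) adds to F4 to give the aldol F5 as a carbinol mixture. Dess–Martin periodinane oxidises this to the 1,3-diketone F6. 1 M HCl in THF then removes the primary silyl ether, cyclodehydrates the hydroxy diketone to the dihydropyranone and hydrolyses the ketal, coming back to the route at 23.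

Third, step 6. The β-silyloxy imide may eliminate on enolisation, or the enolate may add poorly to the hindered α,α-dialkoxy aldehyde. The fallback replaces the auxiliary aldol by a catalytic ketene–aldehyde cycloaddition and sets out from 11 and 10. 1-Chloro-N,N,2-trimethylprop-1-en-1-amine (CH2Cl2, 0 °C) converts 11 into the acid chloride F7. Alkaloid-catalysed acyl halide–aldehyde cyclocondensation of F7 with 10 (O-trimethylsilylquinidine or its quinine pseudoenantiomer as needed, LiClO4, i-Pr2NEt, CH2Cl2/Et2O, −78 °C) gives the cis-β-lactone F8, the syn-aldol equivalent. Opening F8 at the acyl carbon with MeNHOMe·HCl/AlMe3 gives the β-hydroxy Weinreb amide and comes back to the route at 17, bypassing steps 5–7.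

**Further compounds**

F1 | step 10 | (3R)-3-[(1R)-1-[(tert-butyldimethylsilyl)oxy]-2,2-dimethoxypropyl]-6-[(1E,3Z,5S)-3,5-dimethylhepta-1,3-dien-1-yl]-4-[(Z)-2-ethoxyethenyl]-3,4-dihydro-2H-pyran-4-ol (C4 epimers) | CC[C@H](C)/C=C(C)\C=C\C1=CC(O)(/C=C\OCC)[C@H](CO1)[C@@H](O[Si](C)(C)C(C)(C)C)C(C)(OC)OC
F2 | step 10 | (2E)-2-{(3R)-3-[(1R)-1-[(tert-butyldimethylsilyl)oxy]-2-oxopropyl]-6-[(1E,3Z,5S)-3,5-dimethylhepta-1,3-dien-1-yl]-2,3-dihydro-4H-pyran-4-ylidene}acetaldehyde | CC[C@H](C)/C=C(C)\C=C\C1=C\C(=C\C=O)[C@H](CO1)[C@@H](O[Si](C)(C)C(C)(C)C)C(C)=O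
F3 | step 9 | (3R,4R)-4-[(tert-butyldimethylsilyl)oxy]-3-{[(tert-butyldimethylsilyl)oxy]methyl}-5,5-dimethoxyhexan-2-one | CC(=O)[C@H](CO[Si](C)(C)C(C)(C)C)[C@@H](O[Si](C)(C)C(C)(C)C)C(C)(OC)OC
F4 | step 9 | (2E,4Z,6S)-4,6-dimethylocta-2,4-dienal | CC[C@H](C)/C=C(C)\C=C\C=O
F5 | step 9 | (3R,4R,8E,10Z,12S)-3-[(tert-butyldimethylsilyl)oxy]-4-{[(tert-butyldimethylsilyl)oxy]methyl}-7-hydroxy-2,2-dimethoxy-10,12-dimethyltetradeca-8,10-dien-5-one (C7 epimers) | CC[C@H](C)/C=C(C)\C=C\C(O)CC(=O)[C@H](CO[Si](C)(C)C(C)(C)C)[C@@H](O[Si](C)(C)C(C)(C)C)C(C)(OC)OC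
F6 | step 9 | (3R,4R,8E,10Z,12S)-3-[(tert-butyldimethylsilyl)oxy]-4-{[(tert-butyldimethylsilyl)oxy]methyl}-2,2-dimethoxy-10,12-dimethyltetradeca-8,10-diene-5,7-dione | CC[C@H](C)/C=C(C)\C=C\C(=O)CC(=O)[C@H](CO[Si](C)(C)C(C)(C)C)[C@@H](O[Si](C)(C)C(C)(C)C)C(C)(OC)OC
F7 | step 6 | 3-[(tert-butyldimethylsilyl)oxy]propanoyl chloride | CC(C)(C)[Si](C)(C)OCCC(Cl)=O
F8 | step 6 | (3R,4R)-3-{[(tert-butyldimethylsilyl)oxy]methyl}-4-(1,1-dimethoxyethyl)oxetan-2-one | O=C1O[C@@H](C(C)(OC)OC)[C@H]1CO[Si](C)(C)C(C)(C)C
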